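**Strategy.** The lower (epicatechin) unit is disconnected at its aryl ether bond O1–C8a and, in the same operation, at the interflavan bond C8(lower)–C4(upper). The precursor is an open-chain (1R,2R)-1,3-diarylpropan-1-ol whose ring A carries fluorine at C8a. That fluorine directs lithiation to C8 and then leaves: the C8a≡C8 aryne is closed by the C2 alkoxide (retention, so the syn alcohol becomes the 2,3-cis pyran) and the resulting 8-lithio chroman adds to an (R)-flavanone. The feature exploited is that C8a is the only oxygenated carbon of ring A flanked by both carbon substituents, C4a and C8. Dehydration and hydroboration then set the all-trans 5-deoxy upper unit.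

Key step: step 9

Remark on the chemistry: the structure is read as upper 5-deoxy unit (2S,3R,4R), 2,3-trans-3,4-trans, and lower unit (2R,3R), 2,3-cis.

Step 1
Reactants: 1 1,3,5-trifluorobenzene
Product: 3 1,3-bis(benzyloxy)-5-fluorobenzene, via monoether 2 (not isolated)
Conditions: BnOH (2.1 equiv), NaH, NMP, 0 → 90 °C
Reagents that add atoms: benzyl alcohol, OCc1ccccc1
Why: Two-fold nucleophilic aromatic substitution by sodium benzyloxide, in which each fluorine replaced by the less electron-withdrawing benzyloxy group slows the next substitution, so that two equivalents of alkoxide should stop at the bis-ether.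

Step 2
Reactants: 3 1,3-bis(benzyloxy)-5-fluorobenzene; 4 (R)-trityl glycidyl ether
Product: 6 (2R)-1-[2,4-bis(benzyloxy)-6-fluorophenyl]-3-(triphenylmethoxy)propan-2-ol, via aryllithium 5 (not isolated)
Conditions: n-BuLi, THF, −78 °C; then 4, BF3·OEt2, −78 °C
Reagents that add atoms: none
Why: Directed ortho-lithiation at the C–H flanked by fluorine and a benzyloxy group (the most acidic site, the aryllithium being stable at −78 °C) followed by BF3-promoted SN2 opening of the epoxide at its CH2 terminus forms the C4–C4a bond, while the stereocentre of 4 (the future C3) is not touched.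

Step 3
Reactants: 6 (2R)-1-[2,4-bis(benzyloxy)-6-fluorophenyl]-3-(triphenylmethoxy)propan-2-ol
Product: 7 1,5-bis(benzyloxy)-2-[(2R)-2-(benzyloxy)-3-(triphenylmethoxy)propyl]-3-fluorobenzene
Conditions: NaH, BnBr, Bu4NI (cat.), THF/DMF, 0 °C → rt
Reagents that add atoms: benzyl bromide, BrCc1ccccc1
Why: Williamson etherification, in which the alkoxide is benzylated at or below room temperature, where displacement of the unactivated aryl fluoride does not compete and the trityl group cannot migrate.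

Step 4
Reactants: 7 1,5-bis(benzyloxy)-2-[(2R)-2-(benzyloxy)-3-(triphenylmethoxy)propyl]-3-fluorobenzene
Product: 8 (2R)-2-(benzyloxy)-3-[2,4-bis(benzyloxy)-6-fluorophenyl]propan-1-ol
Conditions: p-TsOH·H2O (cat.), MeOH/CH2Cl2, rt
Reagents that add atoms: none
Why: Acid-catalysed solvolysis of the trityl ether through the trityl cation, which methanol traps, leaves benzyl ethers and the aryl fluoride untouched.

Step 5
Reactants: 8 (2R)-2-(benzyloxy)-3-[2,4-bis(benzyloxy)-6-fluorophenyl]propan-1-ol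
Product: 9 (2R)-2-(benzyloxy)-3-[2,4-bis(benzyloxy)-6-fluorophenyl]propanal
Conditions: Dess–Martin periodinane, CH2Cl2, 0 °C → rt
Reagents that add atoms: none
Why: Dess–Martin oxidation under nearly neutral conditions should give the α-benzyloxy aldehyde without epimerisation, and it is used at once.

Step 6
Reactants: 9 (2R)-2-(benzyloxy)-3-[2,4-bis(benzyloxy)-6-fluorophenyl]propanal; 10 1,2-bis(benzyloxy)-4-bromobenzene
Product: 12 (1R,2R)-2-(benzyloxy)-1-[3,4-bis(benzyloxy)phenyl]-3-[2,4-bis(benzyloxy)-6-fluorophenyl]propan-1-ol, via Grignard reagent 11 (not isolated)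
Conditions: 10, Mg, THF, rt; then added to 9 premixed with MgBr2·OEt2, CH2Cl2, −78 °C
Reagents that add atoms: none
Why: Chelation-controlled Grignard addition, in which magnesium bridges the aldehyde oxygen and the α-benzyloxy oxygen and the aryl group adds to the face opposite the arylmethyl substituent, should give the syn (1R,2R) alcohol, leaving the benzylic hydroxyl as the only free one.

Step 7
Reactants: 13 7-hydroxy-4H-chromen-4-one
Product: 14 7-(benzyloxy)-4H-chromen-4-one
Conditions: BnBr, K2CO3, DMF, 60 °C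
Reagents that add atoms: benzyl bromide, BrCc1ccccc1
Why: Williamson O-benzylation of the phenol.

Step 8
Reactants: 14 7-(benzyloxy)-4H-chromen-4-one; 15 [4-(benzyloxy)phenyl]boronic acid
Product: 16 (2R)-7-(benzyloxy)-2-[4-(benzyloxy)phenyl]chroman-4-one
Conditions: Pd(OCOCF3)2 (5 mol %), (S)-t-BuPyOX (6 mol %), NH4PF6 (30 mol %), H2O (5 equiv), ClCH2CH2Cl, 60 °C
Reagents that add atoms: none
Why: Asymmetric conjugate addition of the arylboronic acid to the chromone through a cationic arylpalladium complex of the chiral pyridine–oxazoline ligand, which selects the face of C2 (the 2R product is expected with the (S)-ligand by analogy with cyclic enones, the antipodal ligand being used should the sense prove opposite), in a base-free medium that avoids racemisation by ring opening.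

Step 9
Reactants: 12 (1R,2R)-2-(benzyloxy)-1-[3,4-bis(benzyloxy)phenyl]-3-[2,4-bis(benzyloxy)-6-fluorophenyl]propan-1-ol; 16 (2R)-7-(benzyloxy)-2-[4-(benzyloxy)phenyl]chroman-4-one
Product: 21 (2R)-7-(benzyloxy)-2-[4-(benzyloxy)phenyl]-4-{(2R,3R)-3,5,7-tris(benzyloxy)-2-[3,4-bis(benzyloxy)phenyl]chroman-8-yl}chroman-4-ol (C4 epimers), via C8-lithiated lithium alkoxide 17 (not isolated), via aryne lithium alkoxide 18 (not isolated), via 8-lithio chroman 19 (not isolated), via arylcerium dichloride 20 (not isolated)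
Conditions: n-BuLi (2.1 equiv), THF (dilute), −78 °C; −78 → −20 °C; recool, anhydrous CeCl3, −78 °C; then 16, −78 → 0 °C; H2O
Reagents that add atoms: none
Why: Proposed new method: n-BuLi first forms the lithium alkoxide of the C2 hydroxyl and then lithiates C8, the C–H flanked by the C8a fluorine and the C7 benzyloxy group (17); on warming LiF is lost, the C8a≡C8 aryne 18 is attacked in the ring plane by the tethered alkoxide at C8a, and the 8-lithio chroman 19 is transmetallated with CeCl3 and adds to the C4 carbonyl of 16. The closest known reaction types are the capture of arynes by pendant alcohols to give chromans and anionic aryne cyclisations of tethered carbon or nitrogen nucleophiles with electrophilic trapping of the resulting aryllithium; addition of an 8-lithiated benzylated flavan-3-ol to a flavan-4-one is also known, but the combination with a tethered alkoxide in one flask is not. The pyran ring closes in a 6-exo-dig mode (O1 onto C8a, with C8 outside the ring). Because the bond is made at oxygen, C2 and C3 keep the (R,R) configuration of 12 and its syn relationship becomes the 2,3-cis arrangement, whereas the new carbinol centre C4 of the upper unit is uncontrolled and is erased in step 10. The step needs lithiation at C8 and not C6 (secured by the fluorine), attack of oxygen at C8a and not C8 (secured by the four-atom tether and by the C7 benzyloxy group, next to which the aryl anion develops), closure of the six- and not the five-membered ring (secured because the C3 oxygen is benzylated) and 1,2-addition instead of enolisation and ring opening of 16 (secured by the organocerium and by the unsubstituted C5 of the 5-deoxy ring A of 16).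

Step 10
Reactants: 21 (2R)-7-(benzyloxy)-2-[4-(benzyloxy)phenyl]-4-{(2R,3R)-3,5,7-tris(benzyloxy)-2-[3,4-bis(benzyloxy)phenyl]chroman-8-yl}chroman-4-ol (C4 epimers)
Product: 22 (2R)-7-(benzyloxy)-2-[4-(benzyloxy)phenyl]-4-{(2R,3R)-3,5,7-tris(benzyloxy)-2-[3,4-bis(benzyloxy)phenyl]chroman-8-yl}-2H-chromene
Conditions: PPTS (10 mol %), toluene, 4 Å MS, 40 °C
Reagents that add atoms: none
Why: Acid-catalysed E1 dehydration through the doubly benzylic C4 cation (stabilised by the para 7-benzyloxy group), which can lose only a C3 proton, so that both C4 epimers converge on the flav-3-ene while C2 is untouched.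

Step 11
Reactants: 22 (2R)-7-(benzyloxy)-2-[4-(benzyloxy)phenyl]-4-{(2R,3R)-3,5,7-tris(benzyloxy)-2-[3,4-bis(benzyloxy)phenyl]chroman-8-yl}-2H-chromene
Product: 24 (2S,3R,4R)-7-(benzyloxy)-2-[4-(benzyloxy)phenyl]-4-{(2R,3R)-3,5,7-tris(benzyloxy)-2-[3,4-bis(benzyloxy)phenyl]chroman-8-yl}chroman-3-ol, via alkylborane 23 (not isolated)
Conditions: BH3·THF (3 equiv), THF, 0 °C → rt; then aq. NaOH, H2O2, 0 °C → rt
Reagents that add atoms: hydrogen peroxide, OO
Why: Hydroboration–oxidation, in which boron adds to the less substituted C3 and hydrogen to C4 in a syn fashion on the face opposite the C2 aryl group and oxidation proceeds with retention, should place the 3-hydroxyl trans to the 2-aryl group and the 4-aryl group trans to the hydroxyl, that is (2S,3R,4R).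

Step 12
Reactants: 24 (2S,3R,4R)-7-(benzyloxy)-2-[4-(benzyloxy)phenyl]-4-{(2R,3R)-3,5,7-tris(benzyloxy)-2-[3,4-bis(benzyloxy)phenyl]chroman-8-yl}chroman-3-ol
Product: 25 target
Conditions: H2 (1 atm), Pd(OH)2/C, THF/MeOH, rt
Reagents that add atoms: none
Why: Hydrogenolysis of the seven benzyl ethers over Pd(OH)2 on carbon, under mild conditions that should retain the cyclic benzylic C2–O bonds and the C4–C8 diarylmethine bond, as is usual for benzylated proanthocyanidins.

**Compound list**

1 | 1,3,5-trifluorobenzene | Fc1cc(F)cc(F)c1 | starting material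
2 | 1-(benzyloxy)-3,5-difluorobenzene | Fc1cc(F)cc(OCc2ccccc2)c1 | intermediate
3 | 1,3-bis(benzyloxy)-5-fluorobenzene | Fc1cc(OCc2ccccc2)cc(OCc2ccccc2)c1 | intermediate
4 | (R)-trityl glycidyl ether, (2R)-2-[(triphenylmethoxy)methyl]oxirane | C1O[C@H]1COC(c1ccccc1)(c1ccccc1)c1ccccc1 | starting material
5 | [2,4-bis(benzyloxy)-6-fluorophenyl]lithium | [Li]c1c(F)cc(OCc2ccccc2)cc1OCc1ccccc1 | intermediate
6 | (2R)-1-[2,4-bis(benzyloxy)-6-fluorophenyl]-3-(triphenylmethoxy)propan-2-ol | O[C@H](Cc1c(F)cc(OCc2ccccc2)cc1OCc1ccccc1)COC(c1ccccc1)(c1ccccc1)c1ccccc1 | intermediate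
7 | 1,5-bis(benzyloxy)-2-[(2R)-2-(benzyloxy)-3-(triphenylmethoxy)propyl]-3-fluorobenzene | c1ccccc1CO[C@H](Cc1c(F)cc(OCc2ccccc2)cc1OCc1ccccc1)COC(c1ccccc1)(c1ccccc1)c1ccccc1 | intermediate
8 | (2R)-2-(benzyloxy)-3-[2,4-bis(benzyloxy)-6-fluorophenyl]propan-1-ol | c1ccccc1CO[C@H](Cc1c(F)cc(OCc2ccccc2)cc1OCc1ccccc1)CO | intermediate
9 | (2R)-2-(benzyloxy)-3-[2,4-bis(benzyloxy)-6-fluorophenyl]propanal | c1ccccc1CO[C@H](Cc1c(F)cc(OCc2ccccc2)cc1OCc1ccccc1)C=O | intermediate
10 | 1,2-bis(benzyloxy)-4-bromobenzene | Brc1ccc(OCc2ccccc2)c(OCc2ccccc2)c1 | starting material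
11 | [3,4-bis(benzyloxy)phenyl]magnesium bromide | Br[Mg]c1ccc(OCc2ccccc2)c(OCc2ccccc2)c1 | intermediate
12 | (1R,2R)-2-(benzyloxy)-1-[3,4-bis(benzyloxy)phenyl]-3-[2,4-bis(benzyloxy)-6-fluorophenyl]propan-1-ol | c1ccccc1CO[C@H](Cc1c(F)cc(OCc2ccccc2)cc1OCc1ccccc1)[C@H](O)c1ccc(OCc2ccccc2)c(OCc2ccccc2)c1 | intermediate
13 | 7-hydroxy-4H-chromen-4-one | O=c1ccoc2cc(O)ccc12 | starting material
14 | 7-(benzyloxy)-4H-chromen-4-one | O=c1ccoc2cc(OCc3ccccc3)ccc12 | intermediate
15 | [4-(benzyloxy)phenyl]boronic acid | OB(O)c1ccc(OCc2ccccc2)cc1 | starting material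
16 | (2R)-7-(benzyloxy)-2-[4-(benzyloxy)phenyl]chroman-4-one | O=C1C[C@H](c2ccc(OCc3ccccc3)cc2)Oc2cc(OCc3ccccc3)ccc21 | intermediate
17 | lithium alkoxide of 12 lithiated at C8 (between F and OBn) | c1ccccc1CO[C@H](Cc1c(F)c([Li])c(OCc2ccccc2)cc1OCc1ccccc1)[C@H](O[Li])c1ccc(OCc2ccccc2)c(OCc2ccccc2)c1 | intermediate
18 | C8a≡C8 aryne bearing the lithium alkoxide side chain | c1ccccc1CO[C@H](CC1=C(OCc2ccccc2)C=C(OCc2ccccc2)C#C1)[C@H](O[Li])c1ccc(OCc2ccccc2)c(OCc2ccccc2)c1 | intermediate
19 | {(2R,3R)-3,5,7-tris(benzyloxy)-2-[3,4-bis(benzyloxy)phenyl]chroman-8-yl}lithium | [Li]c1c(OCc2ccccc2)cc(OCc2ccccc2)c2c1O[C@H](c1ccc(OCc3ccccc3)c(OCc3ccccc3)c1)[C@H](OCc1ccccc1)C2 | intermediate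
20 | {(2R,3R)-3,5,7-tris(benzyloxy)-2-[3,4-bis(benzyloxy)phenyl]chroman-8-yl}cerium dichloride | Cl[Ce](Cl)c1c(OCc2ccccc2)cc(OCc2ccccc2)c2c1O[C@H](c1ccc(OCc3ccccc3)c(OCc3ccccc3)c1)[C@H](OCc1ccccc1)C2 | intermediate
21 | (2R)-7-(benzyloxy)-2-[4-(benzyloxy)phenyl]-4-{(2R,3R)-3,5,7-tris(benzyloxy)-2-[3,4-bis(benzyloxy)phenyl]chroman-8-yl}chroman-4-ol, C4 epimers | c1ccccc1COc1ccc([C@@H]2Oc3cc(OCc4ccccc4)ccc3C(O)(c3c(OCc4ccccc4)cc(OCc4ccccc4)c4c3O[C@H](c3ccc(OCc5ccccc5)c(OCc5ccccc5)c3)[C@H](OCc3ccccc3)C4)C2)cc1 | intermediate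
22 | (2R)-7-(benzyloxy)-2-[4-(benzyloxy)phenyl]-4-{(2R,3R)-3,5,7-tris(benzyloxy)-2-[3,4-bis(benzyloxy)phenyl]chroman-8-yl}-2H-chromene | c1ccccc1COc1ccc([C@@H]2Oc3cc(OCc4ccccc4)ccc3C(c3c(OCc4ccccc4)cc(OCc4ccccc4)c4c3O[C@H](c3ccc(OCc5ccccc5)c(OCc5ccccc5)c3)[C@H](OCc3ccccc3)C4)=C2)cc1 | intermediate
23 | C3-boranyl adduct of 22 (boron at C3 trans to the 2-aryl group, hydrogen at C4 cis to boron) | c1ccccc1COc1ccc([C@@H]2Oc3cc(OCc4ccccc4)ccc3[C@H](c3c(OCc4ccccc4)cc(OCc4ccccc4)c4c3O[C@H](c3ccc(OCc5ccccc5)c(OCc5ccccc5)c3)[C@H](OCc3ccccc3)C4)[C@H]2B)cc1 | intermediate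
24 | (2S,3R,4R)-7-(benzyloxy)-2-[4-(benzyloxy)phenyl]-4-{(2R,3R)-3,5,7-tris(benzyloxy)-2-[3,4-bis(benzyloxy)phenyl]chroman-8-yl}chroman-3-ol | c1ccccc1COc1ccc([C@@H]2Oc3cc(OCc4ccccc4)ccc3[C@H](c3c(OCc4ccccc4)cc(OCc4ccccc4)c4c3O[C@H](c3ccc(OCc5ccccc5)c(OCc5ccccc5)c3)[C@H](OCc3ccccc3)C4)[C@H]2O)cc1 | intermediate
25 | (2R,3R)-2-(3,4-dihydroxyphenyl)-8-[(2S,3R,4R)-3,7-dihydroxy-2-(4-hydroxyphenyl)chroman-4-yl]chromane-3,5,7-triol | Oc1ccc([C@@H]2Oc3cc(O)ccc3[C@H](c3c(O)cc(O)c4c3O[C@H](c3ccc(O)c(O)c3)[C@H](O)C4)[C@H]2O)cc1 | target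

**Totals.** 12 steps in all. The longest linear sequence is 10 steps (steps 1–6 and 9–12); the flavanone branch (steps 7–8) joins at step 9.

**Steps most likely to fail**

Step 9 (proposed new method). The cascade may fail through misdirected or incomplete lithiation, intermolecular capture of the aryne, or protonation and enolisation in place of carbonyl addition. The fallback uses known chemistry, sets out from 12 and returns at 21. The potassium alkoxide of 12 (KN(SiMe3)2, THF/DMF, 60 °C) displaces the fluoride by intramolecular nucleophilic aromatic substitution, which forms the same O1–C8a bond with retention at C2 and gives penta-O-benzyl-(−)-epicatechin F1. NBS (CH2Cl2, −78 → 0 °C) brominates ring A at C8 to give the 8-bromo compound F2. Bromine–lithium exchange (t-BuLi, THF, −78 °C), CeCl3 and addition of 16 then give 21.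

Step 11. The hydroboration of the hindered trisubstituted alkene may be sluggish, may take place on the wrong face, or may be followed by β-elimination of boron with opening of the pyran ring. The fallback abandons the alkene for the classical acid-promoted interflavan coupling; it sets out from 16 and 12 and returns at 24. Flavanone 16 is converted (TMSOTf, Et3N, CH2Cl2, 0 °C) into the silyl enol ether F3. Oxidation with dimethyldioxirane (acetone, −40 °C) anti to the 2-aryl group, followed by dilute acid, gives the trans-3-hydroxyflavanone F4. NaBH4 (THF/MeOH, 0 °C) gives the flavan-3,4-diol F5. BF3·OEt2 (CH2Cl2, −78 → 0 °C) ionises C4 of F5, and the cation is captured anti to the 3-hydroxyl by C8 of penta-O-benzyl-(−)-epicatechin F1 (made from 12 by the ring closure described for step 9), which should give 24.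

Step 8. The electron-rich chromone may convert poorly, or the enantioselectivity may be insufficient. The fallback replaces asymmetric catalysis by a kinetic resolution; it sets out from 14 and 15 and returns at 16. Conjugate addition with the achiral catalyst Pd(OCOCF3)2/2,2′-bipyridine gives the racemic flavanone F6. Asymmetric transfer hydrogenation with RuCl(p-cymene)[(S,S)-TsDPEN] in HCO2H/Et3N, stopped near half conversion, should reduce the (2S)-ketone to the cis-flavan-4-ol F7 and leave (2R)-16, which is separated by chromatography.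

**Further compounds**

F1 | step 9 | (2R,3R)-3,5,7-tris(benzyloxy)-2-[3,4-bis(benzyloxy)phenyl]chromane (penta-O-benzyl-(−)-epicatechin) | c1c(OCc2ccccc2)cc(OCc2ccccc2)c2c1O[C@H](c1ccc(OCc3ccccc3)c(OCc3ccccc3)c1)[C@H](OCc1ccccc1)C2
F2 | step 9 | (2R,3R)-3,5,7-tris(benzyloxy)-2-[3,4-bis(benzyloxy)phenyl]-8-bromochromane | Brc1c(OCc2ccccc2)cc(OCc2ccccc2)c2c1O[C@H](c1ccc(OCc3ccccc3)c(OCc3ccccc3)c1)[C@H](OCc1ccccc1)C2
F3 | step 11 | (2R)-7-(benzyloxy)-2-[4-(benzyloxy)phenyl]-4-[(trimethylsilyl)oxy]-2H-chromene | c1ccccc1COc1ccc([C@@H]2Oc3cc(OCc4ccccc4)ccc3C(O[Si](C)(C)C)=C2)cc1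
F4 | step 11 | (2S,3S)-7-(benzyloxy)-2-[4-(benzyloxy)phenyl]-3-hydroxychroman-4-one | c1ccccc1COc1ccc([C@@H]2Oc3cc(OCc4ccccc4)ccc3C(=O)[C@H]2O)cc1
F5 | step 11 | (2S,3R,4S)-7-(benzyloxy)-2-[4-(benzyloxy)phenyl]chromane-3,4-diol | c1ccccc1COc1ccc([C@@H]2Oc3cc(OCc4ccccc4)ccc3[C@H](O)[C@H]2O)cc1
F6 | step 8 | racemic 7-(benzyloxy)-2-[4-(benzyloxy)phenyl]chroman-4-one | O=C1CC(c2ccc(OCc3ccccc3)cc2)Oc2cc(OCc3ccccc3)ccc21
F7 | step 8 | (2S,4S)-7-(benzyloxy)-2-[4-(benzyloxy)phenyl]chroman-4-ol | O[C@H]1C[C@@H](c2ccc(OCc3ccccc3)cc2)Oc2cc(OCc3ccccc3)ccc21
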